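The dihydrobenzofuran is disconnected across O1–C2 and C3a–C3, so that the furan ring (ring B) arises by an enantioselective palladium-catalysed oxyarylation of the (E)-alkene of silyl-protected isoeugenol with an ortho-iodophenol. The step exploits the adjacent O1/C3a pair on the benzo ring (ring A) and the trans C2-aryl/C3-methyl pattern, which is the E-alkene geometry carried through a syn addition; both ring stereocentres form in this one event. The precursor phenol carries iodine at the future C3a and bromine at C5; the bromine is later exchanged for an (S)-lactate-derived acyl group, whose stereocentre directs a chelation-controlled reduction to the erythro diol.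

Key step: step 3

Locants: benzofuran numbering O1, C2, C3, C3a, C4 to C7, C7a; side chain C1' (benzylic) and C2'.

Assumption: the sense of asymmetric induction of the chiral bisphosphine in step 3 cannot be predicted with confidence; the ligand antipode that delivers the (2S,3S) product is the one meant.

Step 1
Reactants: 1 4-bromo-2-methoxyphenol
Product: 2 4-bromo-2-iodo-6-methoxyphenol
Conditions: NIS (1.05 equiv), TsOH·H2O (10 mol%), MeCN, 0 °C to rt
Reagents that add atoms: N-iodosuccinimide, O=C1CCC(=O)N1I
Why: Electrophilic aromatic iodination, in which the free hydroxyl directs to its only open ortho position (para is blocked by bromine), as in the halogenation of other 4-substituted guaiacols.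

Step 2
Reactants: 3 (E)-isoeugenol
Product: 4 tert-butyl{2-methoxy-4-[(E)-prop-1-enyl]phenoxy}dimethylsilane
Conditions: TBSCl, imidazole, DMF, rt
Reagents that add atoms: tert-butyldimethylsilyl chloride, CC(C)(C)[Si](C)(C)Cl
Why: Silyl ether formation masks the acidic phenol against the silver base of step 3 and the organolithium of step 5, and leaves the E-alkene untouched.

Step 3
Reactants: 2 4-bromo-2-iodo-6-methoxyphenol; 4 tert-butyl{2-methoxy-4-[(E)-prop-1-enyl]phenoxy}dimethylsilane
Product: 5 tert-butyl{4-[(2S,3S)-5-bromo-7-methoxy-3-methyl-2,3-dihydro-1-benzofuran-2-yl]-2-methoxyphenoxy}dimethylsilane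
Conditions: Pd2(dba)3 (2.5 mol%), the appropriate DTBM-SEGPHOS enantiomer (6 mol%), Ag2CO3 (1.2 equiv), toluene, 60 °C
Reagents that add atoms: none
Why: Proposed new method: oxidative addition of zerovalent palladium into the C–I bond of 2, iodide abstraction and phenol deprotonation by Ag2CO3, then syn migratory insertion of the (E)-alkene of 4 should place the aryl carbon on the methyl-bearing alkene carbon and palladium on the benzylic carbon, where the electron-rich arene stabilises it as an η3-benzyl. The resulting six-membered palladium aryloxide should close ring B by C–O reductive elimination with retention, so the five-membered ring forms by reductive elimination from a six-membered oxapalladacycle and not by an ionic cyclisation. The closest known reactions are the racemic Heck oxyarylation of propenylarenes and chromenes with ortho-functionalised phenols and the enantioselective palladium-catalysed syn-carboetherification of dihydrofurans with 2-bromophenols; enantiocontrol with an acyclic propenylarene is the untested element. C3 is set by the chiral bisphosphine through face selection in the insertion, and C2 follows from the syn addition across the E-alkene, which translates into the trans-2,3 relationship; a stepwise closure through the benzylic cation would converge on the same, more stable trans isomer. The step needs chemoselectivity for C–I over C–Br (weaker C–I bond, mild temperature), aryl delivery to the non-benzylic carbon (benzylic stabilisation of palladium) and suppression of β-hydride elimination (chelating aryloxide and a cationic, bidentate-ligated palladium centre with no open cis site).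

Step 4
Reactants: 6 ethyl (2S)-2-(tert-butyldimethylsilyloxy)propanoate
Product: 7 (2S)-2-(tert-butyldimethylsilyloxy)-N-methoxy-N-methylpropanamide
Conditions: MeNH(OMe)·HCl (1.5 equiv), i-PrMgCl (3.0 equiv), THF, −20 to 0 °C
Reagents that add atoms: N,O-dimethylhydroxylamine hydrochloride, CNOC.Cl
Why: Weinreb amide formation by aminolysis of the ester with the chloromagnesium amide at low temperature, which should proceed without enolisation and so retain the lactate stereocentre.

Step 5
Reactants: 5 tert-butyl{4-[(2S,3S)-5-bromo-7-methoxy-3-methyl-2,3-dihydro-1-benzofuran-2-yl]-2-methoxyphenoxy}dimethylsilane; 7 (2S)-2-(tert-butyldimethylsilyloxy)-N-methoxy-N-methylpropanamide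
Product: 10 (2S)-2-(tert-butyldimethylsilyloxy)-1-[(2S,3S)-2-[4-(tert-butyldimethylsilyloxy)-3-methoxyphenyl]-7-methoxy-3-methyl-2,3-dihydro-1-benzofuran-5-yl]propan-1-one, via aryllithium 8 (not isolated), via tetrahedral lithium adduct 9 (not isolated)
Conditions: n-BuLi (1.05 equiv), THF, −78 °C; then 7, −78 to −40 °C; sat. aq. NH4Cl
Reagents that add atoms: none
Why: Bromine–lithium exchange followed by Weinreb ketone synthesis, in which the chelated tetrahedral adduct stops the addition at the ketone stage; no stereocentre of the product is formed here, C2' being carried over from the chiral pool.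

Step 6
Reactants: 10 (2S)-2-(tert-butyldimethylsilyloxy)-1-[(2S,3S)-2-[4-(tert-butyldimethylsilyloxy)-3-methoxyphenyl]-7-methoxy-3-methyl-2,3-dihydro-1-benzofuran-5-yl]propan-1-one
Product: 11 (2S)-2-hydroxy-1-[(2S,3S)-2-(4-hydroxy-3-methoxyphenyl)-7-methoxy-3-methyl-2,3-dihydro-1-benzofuran-5-yl]propan-1-one
Conditions: HF·pyridine, pyridine/THF, 0 °C to rt
Reagents that add atoms: none
Why: Fluoride-mediated desilylation under mildly acidic, base-free conditions should cleave both silyl ethers without epimerisation or α-ketol rearrangement of the α-hydroxy ketone.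

Step 7
Reactants: 11 (2S)-2-hydroxy-1-[(2S,3S)-2-(4-hydroxy-3-methoxyphenyl)-7-methoxy-3-methyl-2,3-dihydro-1-benzofuran-5-yl]propan-1-one
Product: 12 (1R,2S)-1-[(2S,3S)-2-(4-hydroxy-3-methoxyphenyl)-7-methoxy-3-methyl-2,3-dihydro-1-benzofuran-5-yl]propane-1,2-diol
Conditions: Zn(BH4)2 (pre-formed solution in Et2O, excess), Et2O/THF, −20 to 0 °C; sat. aq. NH4Cl
Reagents that add atoms: none
Why: Chelation-controlled hydride reduction (Cram chelate model), in which zinc bridges the carbonyl and the free C2' hydroxyl and hydride adds to the face on the side of the C2' hydrogen, which should set C1' as R and give the anti (erythro) 1R,2S diol.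

Compound list
1 | 4-bromo-2-methoxyphenol | COc1cc(Br)ccc1O | starting material
2 | 4-bromo-2-iodo-6-methoxyphenol | COc1cc(Br)cc(I)c1O | intermediate
3 | (E)-isoeugenol, 2-methoxy-4-[(E)-prop-1-enyl]phenol | COc1cc(/C=C/C)ccc1O | starting material
4 | tert-butyl{2-methoxy-4-[(E)-prop-1-enyl]phenoxy}dimethylsilane | COc1cc(/C=C/C)ccc1O[Si](C)(C)C(C)(C)C | intermediate
5 | tert-butyl{4-[(2S,3S)-5-bromo-7-methoxy-3-methyl-2,3-dihydro-1-benzofuran-2-yl]-2-methoxyphenoxy}dimethylsilane | COc1cc([C@H]2Oc3c(OC)cc(Br)cc3[C@@H]2C)ccc1O[Si](C)(C)C(C)(C)C | intermediate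
6 | ethyl (2S)-2-(tert-butyldimethylsilyloxy)propanoate | CCOC(=O)[C@H](C)O[Si](C)(C)C(C)(C)C | starting material
7 | (2S)-2-(tert-butyldimethylsilyloxy)-N-methoxy-N-methylpropanamide | CON(C)C(=O)[C@H](C)O[Si](C)(C)C(C)(C)C | intermediate
8 | {(2S,3S)-2-[4-(tert-butyldimethylsilyloxy)-3-methoxyphenyl]-7-methoxy-3-methyl-2,3-dihydro-1-benzofuran-5-yl}lithium (aryllithium, not isolated) | COc1cc([C@H]2Oc3c(OC)cc([Li])cc3[C@@H]2C)ccc1O[Si](C)(C)C(C)(C)C | intermediate
9 | lithium alkoxide of the N-methoxy-N-methyl hemiaminal formed from 8 and 7 (tetrahedral adduct, configuration at the hemiaminal carbon not defined, not isolated) | COc1cc([C@H]2Oc3c(OC)cc(C(O[Li])(N(C)OC)[C@H](C)O[Si](C)(C)C(C)(C)C)cc3[C@@H]2C)ccc1O[Si](C)(C)C(C)(C)C | intermediate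
10 | (2S)-2-(tert-butyldimethylsilyloxy)-1-[(2S,3S)-2-[4-(tert-butyldimethylsilyloxy)-3-methoxyphenyl]-7-methoxy-3-methyl-2,3-dihydro-1-benzofuran-5-yl]propan-1-one | COc1cc([C@H]2Oc3c(OC)cc(C(=O)[C@H](C)O[Si](C)(C)C(C)(C)C)cc3[C@@H]2C)ccc1O[Si](C)(C)C(C)(C)C | intermediate
11 | (2S)-2-hydroxy-1-[(2S,3S)-2-(4-hydroxy-3-methoxyphenyl)-7-methoxy-3-methyl-2,3-dihydro-1-benzofuran-5-yl]propan-1-one | COc1cc([C@H]2Oc3c(OC)cc(C(=O)[C@H](C)O)cc3[C@@H]2C)ccc1O | intermediate
12 | (1R,2S)-1-[(2S,3S)-2-(4-hydroxy-3-methoxyphenyl)-7-methoxy-3-methyl-2,3-dihydro-1-benzofuran-5-yl]propane-1,2-diol | COc1cc([C@H]2Oc3c(OC)cc([C@@H](O)[C@H](C)O)cc3[C@@H]2C)ccc1O | target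

Total step count: 7. Longest linear sequence: 5 steps (1 or 2, then 3, 5, 6, 7).

Steps most likely to fail

Step 3 (bears the label). Enantiofacial discrimination in the migratory insertion may be poor, and β-hydride elimination may outrun C–O bond formation once the bulky chiral bisphosphine is bound, giving the open arylated alkene. The fallback replaces asymmetric catalysis by resolution. Setting out from 2 and 4, the racemic Heck oxyarylation under achiral conditions (Pd(OAc)2, PPh3, Ag2CO3, acetone, 50 °C), an established reaction type for propenylarenes, should give 5 as a racemate, that is 5 together with its mirror image tert-butyl{4-[(2R,3R)-5-bromo-7-methoxy-3-methyl-2,3-dihydro-1-benzofuran-2-yl]-2-methoxyphenoxy}dimethylsilane F1. Preparative chromatography on a chiral polysaccharide stationary phase should separate the two, and the route is rejoined at 5.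

Step 5. The aryllithium 8 may act as a base toward 7, causing α-deprotonation with loss of configurational purity or simple quenching to the debrominated arene, or the bromine–lithium exchange may be incomplete. The fallback replaces acylation and chelation-controlled reduction by a carbonyl addition under Felkin–Anh control. Setting out from 6, reduction with i-Bu2AlH (CH2Cl2, −78 °C) should give (2S)-2-(tert-butyldimethylsilyloxy)propanal F2. Aryllithium 8, generated from 5 as in step 5, is added to F2 in THF at −78 °C, where the non-chelating silyl ether should favour the anti adduct (1R,2S)-2-(tert-butyldimethylsilyloxy)-1-[(2S,3S)-2-[4-(tert-butyldimethylsilyloxy)-3-methoxyphenyl]-7-methoxy-3-methyl-2,3-dihydro-1-benzofuran-5-yl]propan-1-ol F3. HF·pyridine then removes both silyl groups, and the route is rejoined at the target 12, bypassing 10 and 11.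

Step 7. Facial selectivity may erode if the zinc chelate between the carbonyl and the C2' hydroxyl is not the reacting species, through competing open-chain hydride delivery or interference by the zinc phenoxide. The fallback replaces substrate control by reagent control. Setting out from 11, Noyori asymmetric transfer hydrogenation with RuCl(p-cymene)[(S,S)-TsDPEN] in HCO2H/Et3N at rt should give the 1R carbinol irrespective of chelation; the (S,S) antipode is expected to be the right one by analogy with aryl alkyl ketones. The route is rejoined at 12, and no further compound arises (F0).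

Further compounds
F1 | step 3 | tert-butyl{4-[(2R,3R)-5-bromo-7-methoxy-3-methyl-2,3-dihydro-1-benzofuran-2-yl]-2-methoxyphenoxy}dimethylsilane | COc1cc([C@@H]2Oc3c(OC)cc(Br)cc3[C@H]2C)ccc1O[Si](C)(C)C(C)(C)C
F2 | step 5 | (2S)-2-(tert-butyldimethylsilyloxy)propanal | O=C[C@H](C)O[Si](C)(C)C(C)(C)C
F3 | step 5 | (1R,2S)-2-(tert-butyldimethylsilyloxy)-1-[(2S,3S)-2-[4-(tert-butyldimethylsilyloxy)-3-methoxyphenyl]-7-methoxy-3-methyl-2,3-dihydro-1-benzofuran-5-yl]propan-1-ol | COc1cc([C@H]2Oc3c(OC)cc([C@@H](O)[C@H](C)O[Si](C)(C)C(C)(C)C)cc3[C@@H]2C)ccc1O[Si](C)(C)C(C)(C)C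
F0 | step 7 | none | none
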